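The readings were generated by integration for an exercise; the scatter is artificial.

The unit I reckon in is the turnover per hour: target made per catalyst charged, per hour.

all flasks: free catalyst 19 mol%

| charge | substrate | partner | temperature | remark | time |
|---|---|---|---|---|---|
| green | 1 M | 0.95 equiv | 95 °C | run made earlier |  |
| epsilon | 0.50 M | 0.950 equiv | 95 °C |  | 40 h |
| alpha | 0.50 M | 0.950 equiv | 80 °C |  | 40 h |
| beta | 0.50 M | 0.950 equiv |  | at 80 °C until 12 h, from then on at 95 °C | 40 h |

green run (percent of the substrate charged)

| time / h | target / % | substrate / % |
|---|---|---|
| 0.500 | 9 | 73 |
| 1.33 | 28 | 57 |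
| 2.50 | 45 | 33 |
| 4.00 | 66 | 11 |

(standard deviation of a reading: 2 percentage points)

- the earlier runs do not show what temperature does; that part of a forecast is a guess
- no earlier run changes the charge of free catalyst; that part of a forecast is a guess

- the best flask by amount of target, in percent of the substrate charged; "all alike" if 1.5 percentage points covers them all (epsilon / alpha / beta / all alike)
- amount of target at the end, in percent of the substrate charged, epsilon
- amount of target at the end, in percent of the substrate charged, alpha
- amount of target at the end, in percent of the substrate charged, beta

In the green run I get the rate two ways. The target, from first to last reading, climbs at 0.163 M h⁻¹. The substrate, from its charge to the last reading, falls at 0.223 M h⁻¹, faster, so they part and one of them cheats. It is the substrate: by the first reading it has lost 0.180 M that is not target, against 0.190 M of catalyst charged, and I read that as a burst onto the catalyst. Taken from the first reading, the substrate falls at 0.177 M h⁻¹, a difference of 5 percentage points between readings that scatter by 2 points, which I accept.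

Meanwhile the substrate falls from 73% to 11% and the target's slope goes only from 0.180 M h⁻¹ to 0.140 M h⁻¹. I read this as roughly zero order in substrate, with c(catalyst) setting the rate. So the turnover frequency, the target's slope divided by the catalyst charged, is 0.857 h⁻¹.

Partner is the limiting reagent, so the target's ceiling is 95.0%, which takes 5.00 turnovers. No earlier run changes the concentration, so keeping the same frequency at half the concentration is a guess, and I take it for want of a better one. Epsilon then needs 5.83 h. For alpha I guess cooling slows it 4-fold, to 0.214 h⁻¹, and it needs 23.4 h. Beta, warmed at 12 h, needs 14.8 h. On those guesses alpha takes longest and still stays inside 40 h, so I commit to flasks alike, at the ceiling.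

The forecast says all alike, with 90%, 89% and 90% for epsilon, alpha and beta, because “all three flasks should approach the cap”.

Epsilon ends at 89.8%, alpha at 90.1% and beta at 90.1%: all alike, but 5.2 points under my ceiling in epsilon. At 40.0 h epsilon holds partner at 0% and over-reaction product at 2.62%, which the scheme below builds from target and partner. Alpha's 73.2% at 20.0 h is 0.193 h⁻¹ on average, against my guessed 0.214 h⁻¹.

    substrate + free catalyst → catalyst intermediate A (k = 0.260 M⁻¹ min⁻¹, Ea = 79.0 kJ mol⁻¹)
    partner + catalyst intermediate A → catalyst intermediate B (k = 0.0620 M⁻¹ min⁻¹, Ea = 77.0 kJ mol⁻¹)
    catalyst intermediate B → free catalyst + target (k = 0.00530 min⁻¹, Ea = 104 kJ mol⁻¹)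
    partner + target → over-reaction product (k = 2.40 × 10⁻⁴ M⁻¹ min⁻¹, Ea = 106 kJ mol⁻¹)
    (constants at 80 °C)

A neighbour of epsilon, charged with 0.570 equiv of partner, needs 3.00 turnovers, 3.50 h at my frequency, so I expect its ceiling of 57.0%. It gives 55.7% target, with partner at 0% and substrate at 25%.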